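The 2,2-dimethylpyran ring is disconnected at C4–C4a and O1–C2, leaving a fully substituted acylresorcinol and 3-methylbut-2-enal. In one operation a formal [3+3] annulation (condensation to an ortho-quinone methide, then oxa-6π electrocyclisation) forms the aryl–CH bond and the O–CMe2 bond. It exploits ring A: C4a is the only unsubstituted carbon, flanked by the oxygens on C8a and C5, and the C5 hydroxyl is chelated to the C6 ketone, so the C8a oxygen closes the ring. The precursor, a 4,6-dihydroxy-2-methoxy-3-prenyl deoxybenzoin, comes from 5-methoxyresorcinol by Friedel–Crafts acylation and a para-Claisen–Cope prenyl shift.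

Key step: step 6

Remark: the target has no stereocentre. Chromene numbering (O1, C2, C3, C4, C4a, C5 to C8, C8a) is used for the target. Ring A is the hexasubstituted benzene ring and ring B the 4-hydroxyphenyl ring. In the open-chain precursors, ring A positions follow the name of the compound concerned. Compounds 1, 2, 5 and 11 are assumed to be commercially available.

Step 1
Reactants: 1 5-methoxyresorcinol; 2 4-hydroxyphenylacetic acid
Product: 3 1-(2,4-dihydroxy-6-methoxyphenyl)-2-(4-hydroxyphenyl)ethanone
Conditions: BF3·OEt2 (neat, excess), 85 °C; then aq. NaOAc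
Reagents that add atoms: none
Why: Friedel–Crafts acylation of 1 should occur at the ring carbon para to one hydroxyl and ortho to the other (the site electrophiles prefer on phloroglucinol monoethers, two equivalent positions), giving a ketone chelated to the ortho hydroxyl, while ring B of 2 is far less nucleophilic.

Step 2
Reactants: 3 1-(2,4-dihydroxy-6-methoxyphenyl)-2-(4-hydroxyphenyl)ethanone
Product: 4 1-[4-(tert-butyldimethylsilyloxy)-2-hydroxy-6-methoxyphenyl]-2-[4-(tert-butyldimethylsilyloxy)phenyl]ethanone
Conditions: TBSCl (2.1 equiv), imidazole, DMF, 0 °C to rt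
Reagents that add atoms: tert-butyldimethylsilyl chloride (TBSCl), CC(C)(C)[Si](C)(C)Cl
Why: Silyl ether formation should take place at the two unhindered phenols (4-OH of ring A and the ring B hydroxyl), while the 2-OH, hydrogen-bonded to the ketone and flanked by the acyl group, should stay free.

Step 3
Reactants: 4 1-[4-(tert-butyldimethylsilyloxy)-2-hydroxy-6-methoxyphenyl]-2-[4-(tert-butyldimethylsilyloxy)phenyl]ethanone; 5 3-methylbut-2-en-1-ol
Product: 6 1-[4-(tert-butyldimethylsilyloxy)-2-methoxy-6-(3-methylbut-2-enyloxy)phenyl]-2-[4-(tert-butyldimethylsilyloxy)phenyl]ethanone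
Conditions: PPh3, DIAD, THF, 0 °C to rt
Reagents that add atoms: none
Why: A Mitsunobu etherification should alkylate the chelated phenol under neutral conditions, which avoids base-mediated alkylation at the acidic benzylic CH2 of the deoxybenzoin and loss of the aryl silyl ethers.

Step 4
Reactants: 6 1-[4-(tert-butyldimethylsilyloxy)-2-methoxy-6-(3-methylbut-2-enyloxy)phenyl]-2-[4-(tert-butyldimethylsilyloxy)phenyl]ethanone
Product: 9 1-[4-(tert-butyldimethylsilyloxy)-6-hydroxy-2-methoxy-3-(3-methylbut-2-enyl)phenyl]-2-[4-(tert-butyldimethylsilyloxy)phenyl]ethanone, via ortho-dienone 7 (not isolated), via para-dienone 8 (not isolated)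
Conditions: N,N-diethylaniline, 200 °C, sealed tube
Reagents that add atoms: none
Why: An aromatic Claisen rearrangement to the only open ortho carbon should give the congested 1,1-dimethylallyl dienone 7, whose Cope rearrangement moves the allyl unit with a second inversion to the para carbon between OTBS and OMe (8), and enolisation then gives the linear prenyl phenol (para-Claisen–Cope sequence); the stereocentres of 7 and 8 are transient and vanish on aromatisation.

Step 5
Reactants: 9 1-[4-(tert-butyldimethylsilyloxy)-6-hydroxy-2-methoxy-3-(3-methylbut-2-enyl)phenyl]-2-[4-(tert-butyldimethylsilyloxy)phenyl]ethanone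
Product: 10 1-[4,6-dihydroxy-2-methoxy-3-(3-methylbut-2-enyl)phenyl]-2-(4-hydroxyphenyl)ethanone
Conditions: Bu4NF (2.2 equiv), AcOH (2.2 equiv), THF, 0 °C
Reagents that add atoms: none
Why: Fluoride-mediated desilylation should free both phenols, and buffering with acetic acid keeps the medium near neutral so that the prenyl group next to the freed 4-OH does not cyclise to a chroman.

Step 6
Reactants: 10 1-[4,6-dihydroxy-2-methoxy-3-(3-methylbut-2-enyl)phenyl]-2-(4-hydroxyphenyl)ethanone; 11 3-methylbut-2-enal
Product: 13 1-[5-hydroxy-7-methoxy-2,2-dimethyl-8-(3-methylbut-2-enyl)-2H-chromen-6-yl]-2-(4-hydroxyphenyl)ethanone, via ortho-quinone methide 12 (not isolated)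
Conditions: ethylenediammonium diacetate (20 mol %), xylene, 140 °C
Reagents that add atoms: none
Why: The diammonium salt should convert 11 into an iminium ion that is attacked by C5 of ring A of 10, the only unsubstituted carbon of that ring and the one activated by both flanking hydroxyls (Knoevenagel/aldol-type condensation), and loss of the amine gives the ortho-quinone methide 12, a 1-oxatriene. A thermal disrotatory oxa-6π electrocyclisation of the O=C–C=CH–CH=CMe2 unit then closes the six-membered pyran by forming the O–CMe2 bond and restores the aromatic ring, so the aryl–CH bond and the O–C bond arise in one operation. The closest known reaction type is the amine-promoted formal [3+3] chromenylation of resorcinols and acylphloroglucinols with α,β-unsaturated aldehydes. No stereocentre is created. Two selectivities are needed: reaction at ring A and not ring B, secured because ring B is a simple para-alkylphenol that does not condense with enals under these conditions, and closure through the 4-oxygen and not the 6-oxygen, secured because the 6-OH is held in a hydrogen bond to the ketone and the electrocyclisation is reversible, so the isomer that keeps the chelate should prevail.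

Compound list
1 | 5-methoxyresorcinol (3,5-dihydroxyanisole) | COc1cc(O)cc(O)c1 | starting material
2 | 4-hydroxyphenylacetic acid | OC(=O)Cc1ccc(O)cc1 | starting material
3 | 1-(2,4-dihydroxy-6-methoxyphenyl)-2-(4-hydroxyphenyl)ethanone | COc1cc(O)cc(O)c1C(=O)Cc1ccc(O)cc1 | intermediate
4 | 1-[4-(tert-butyldimethylsilyloxy)-2-hydroxy-6-methoxyphenyl]-2-[4-(tert-butyldimethylsilyloxy)phenyl]ethanone | COc1cc(O[Si](C)(C)C(C)(C)C)cc(O)c1C(=O)Cc1ccc(O[Si](C)(C)C(C)(C)C)cc1 | intermediate
5 | 3-methylbut-2-en-1-ol (prenol) | CC(C)=CCO | starting material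
6 | 1-[4-(tert-butyldimethylsilyloxy)-2-methoxy-6-(3-methylbut-2-enyloxy)phenyl]-2-[4-(tert-butyldimethylsilyloxy)phenyl]ethanone | COc1cc(O[Si](C)(C)C(C)(C)C)cc(OCC=C(C)C)c1C(=O)Cc1ccc(O[Si](C)(C)C(C)(C)C)cc1 | intermediate
7 | ortho-dienone: 5-(tert-butyldimethylsilyloxy)-2-{[4-(tert-butyldimethylsilyloxy)phenyl]acetyl}-3-methoxy-6-(2-methylbut-3-en-2-yl)cyclohexa-2,4-dien-1-one (racemic, transient) | COC1=C(C(=O)Cc2ccc(O[Si](C)(C)C(C)(C)C)cc2)C(=O)C(C(C)(C)C=C)C(O[Si](C)(C)C(C)(C)C)=C1 | intermediate
8 | para-dienone: 5-(tert-butyldimethylsilyloxy)-2-{[4-(tert-butyldimethylsilyloxy)phenyl]acetyl}-3-methoxy-4-(3-methylbut-2-enyl)cyclohexa-2,5-dien-1-one (racemic, transient) | COC1=C(C(=O)Cc2ccc(O[Si](C)(C)C(C)(C)C)cc2)C(=O)C=C(O[Si](C)(C)C(C)(C)C)C1CC=C(C)C | intermediate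
9 | 1-[4-(tert-butyldimethylsilyloxy)-6-hydroxy-2-methoxy-3-(3-methylbut-2-enyl)phenyl]-2-[4-(tert-butyldimethylsilyloxy)phenyl]ethanone | COc1c(CC=C(C)C)c(O[Si](C)(C)C(C)(C)C)cc(O)c1C(=O)Cc1ccc(O[Si](C)(C)C(C)(C)C)cc1 | intermediate
10 | 1-[4,6-dihydroxy-2-methoxy-3-(3-methylbut-2-enyl)phenyl]-2-(4-hydroxyphenyl)ethanone | COc1c(CC=C(C)C)c(O)cc(O)c1C(=O)Cc1ccc(O)cc1 | intermediate
11 | 3-methylbut-2-enal (prenal) | CC(C)=CC=O | starting material
12 | ortho-quinone methide: 5-hydroxy-4-[(4-hydroxyphenyl)acetyl]-3-methoxy-2-(3-methylbut-2-enyl)-6-(3-methylbut-2-enylidene)cyclohexa-2,4-dien-1-one | COC1=C(CC=C(C)C)C(=O)C(=CC=C(C)C)C(O)=C1C(=O)Cc1ccc(O)cc1 | intermediate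
13 | 1-[5-hydroxy-7-methoxy-2,2-dimethyl-8-(3-methylbut-2-enyl)-2H-chromen-6-yl]-2-(4-hydroxyphenyl)ethanone | COc1c(CC=C(C)C)c2c(c(O)c1C(=O)Cc1ccc(O)cc1)C=CC(C)(C)O2 | target

Total step count: 6
Longest linear sequence: 6 steps (1 to 13)

Steps most likely to fail

Step 4. The rearrangement may stop after the first [3,3] shift, with dienone 7 enolising to the ortho 1,1-dimethylallyl phenol. The prenyl ether may also simply cleave at 200 °C. Fallback: the annulation is run before the prenyl shift, so that both carbons ortho to the prenyloxy group are substituted and the allyl unit can only come to rest at the para carbon. The fallback sets out from 3 and comes back to the route at 13. Compound 3 and 11 under the conditions of step 6 should give 1-(5-hydroxy-7-methoxy-2,2-dimethyl-2H-chromen-6-yl)-2-(4-hydroxyphenyl)ethanone F1, with the C–C bond formed at the carbon between the two hydroxyls and closure through the non-chelated oxygen. TBSCl (1.1 equiv) and imidazole should silylate ring B only, giving 2-[4-(tert-butyldimethylsilyloxy)phenyl]-1-(5-hydroxy-7-methoxy-2,2-dimethyl-2H-chromen-6-yl)ethanone F2. A Mitsunobu reaction with 5 (PPh3, DIAD) should then give 2-[4-(tert-butyldimethylsilyloxy)phenyl]-1-[7-methoxy-2,2-dimethyl-5-(3-methylbut-2-enyloxy)-2H-chromen-6-yl]ethanone F3. Heating in N,N-diethylaniline should move the prenyl group to C8 by a para-Claisen rearrangement, since C4a and C6 are both blocked, giving 2-[4-(tert-butyldimethylsilyloxy)phenyl]-1-[5-hydroxy-7-methoxy-2,2-dimethyl-8-(3-methylbut-2-enyl)-2H-chromen-6-yl]ethanone F4. Bu4NF with AcOH then frees ring B to give 13.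

Step 6. The quinone methide may close through the chelated oxygen, or the condensation at the hindered ring carbon may be slow enough that the aldehyde oligomerises. Fallback: the pyran oxygen is first attached to its carbon as an aryl propargyl ether, and a thermal cascade then forms the same two bonds. The fallback sets out from 10 and comes back to the route at 13. Alkylation of the most acidic phenol of 10 (the 4-OH, para to the ketone) with 3-chloro-3-methylbut-1-yne (K2CO3, KI, catalytic CuI, acetone, 50 °C) should give 1-[6-hydroxy-2-methoxy-3-(3-methylbut-2-enyl)-4-(2-methylbut-3-yn-2-yloxy)phenyl]-2-(4-hydroxyphenyl)ethanone F5. Heating F5 in xylene at 140 °C should give 13 by propargyl Claisen rearrangement to the only free ortho carbon, 1,5-hydrogen shift and oxa-6π electrocyclisation.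

Step 1. Acylation may take place at the carbon between the two hydroxyls of 1, which would put the methoxy group para to the ketone. Fallback: a symmetric ring is acylated and the methyl group is introduced afterwards. The fallback sets out from 2, with phloroglucinol in place of 1, and comes back to the route at 4. Phloroglucinol and 2 in BF3·OEt2 at 85 °C should give 1-(2,4,6-trihydroxyphenyl)-2-(4-hydroxyphenyl)ethanone F6, all three ring positions being equivalent. TBSCl (2.1 equiv) and imidazole should silylate the two phenols remote from the ketone, giving 1-[4-(tert-butyldimethylsilyloxy)-2,6-dihydroxyphenyl]-2-[4-(tert-butyldimethylsilyloxy)phenyl]ethanone F7. A Mitsunobu methylation (MeOH, PPh3, DIAD) of one of the two equivalent ortho hydroxyls should give 4, the remaining hydroxyl being held by the chelate.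

Further compounds
F1 | step 4 | 1-(5-hydroxy-7-methoxy-2,2-dimethyl-2H-chromen-6-yl)-2-(4-hydroxyphenyl)ethanone | COc1cc2c(c(O)c1C(=O)Cc1ccc(O)cc1)C=CC(C)(C)O2
F2 | step 4 | 2-[4-(tert-butyldimethylsilyloxy)phenyl]-1-(5-hydroxy-7-methoxy-2,2-dimethyl-2H-chromen-6-yl)ethanone | COc1cc2c(c(O)c1C(=O)Cc1ccc(O[Si](C)(C)C(C)(C)C)cc1)C=CC(C)(C)O2
F3 | step 4 | 2-[4-(tert-butyldimethylsilyloxy)phenyl]-1-[7-methoxy-2,2-dimethyl-5-(3-methylbut-2-enyloxy)-2H-chromen-6-yl]ethanone | COc1cc2c(c(OCC=C(C)C)c1C(=O)Cc1ccc(O[Si](C)(C)C(C)(C)C)cc1)C=CC(C)(C)O2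
F4 | step 4 | 2-[4-(tert-butyldimethylsilyloxy)phenyl]-1-[5-hydroxy-7-methoxy-2,2-dimethyl-8-(3-methylbut-2-enyl)-2H-chromen-6-yl]ethanone | COc1c(CC=C(C)C)c2c(c(O)c1C(=O)Cc1ccc(O[Si](C)(C)C(C)(C)C)cc1)C=CC(C)(C)O2
F5 | step 6 | 1-[6-hydroxy-2-methoxy-3-(3-methylbut-2-enyl)-4-(2-methylbut-3-yn-2-yloxy)phenyl]-2-(4-hydroxyphenyl)ethanone | COc1c(CC=C(C)C)c(OC(C)(C)C#C)cc(O)c1C(=O)Cc1ccc(O)cc1
F6 | step 1 | 1-(2,4,6-trihydroxyphenyl)-2-(4-hydroxyphenyl)ethanone | O=C(Cc1ccc(O)cc1)c1c(O)cc(O)cc1O
F7 | step 1 | 1-[4-(tert-butyldimethylsilyloxy)-2,6-dihydroxyphenyl]-2-[4-(tert-butyldimethylsilyloxy)phenyl]ethanone | CC(C)(C)[Si](C)(C)Oc1ccc(CC(=O)c2c(O)cc(O[Si](C)(C)C(C)(C)C)cc2O)cc1
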